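The labdane is cut at C3–C4, so that ring A (C1–C5, C10) closes last and ring B (C5–C10) with C4, C18, C19 and C20 comes intact from (+)-verbenone, whose only extra bond is the cyclobutane bond C4–C7. The key step spends that bond: silyl activation of the C8 ketone releases a C4 cation and a C7=C8 enol ether, and a (Z)-vinylsilane on C10 traps C4 at C3, closing ring A trans-fused in one operation. It exploits the gem-dimethyl quaternary C4 beside the C5–C10 ring fusion. The precursor is a 4-substituted verbanone: silylallyl chain on C10 anti to the gem-dimethyl bridge, methyl acetate arm on C9.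

Key step: step 7

Remark on the chemistry: labdane numbering and α/β descriptors (C20 = β) are used for all compounds, the bicyclic ones included; the target is read as (12Z)-6α-acetoxylabda-12,14-diene-7β,8α-diol (5S,6R,7S,8S,9R,10S), which calls for the (1R,5R) enantiomer of verbenone; compounds 14 and 16 as drawn carry C5 and C10 of the target and C9 as its epimer, so no stereodescriptor had to be corrected; the only redesign is on the way to 14, where a non-ambident allyl nucleophile is used for the hindered conjugate addition and then converted to the silylalkyne; in the by-product list metal ions are written as the salt that the stated quench gives.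

Step 1
Reactants: 1 (1R,5R)-(+)-verbenone; 2 allylmagnesium bromide
Product: 4 4-allyl-4,6,6-trimethylbicyclo[3.1.1]heptan-2-one (allyl anti to the gem-dimethyl bridge), via trimethylsilyl enol ether 3 (not isolated)
Conditions: 2 (1.5 equiv), CuBr·SMe2 (1.5 equiv), LiCl, Me3SiCl (2 equiv), THF, −78 °C; then 1 M HCl, 0 °C
Reagents that add atoms: none
Why: Conjugate addition of a preformed allylcopper reagent activated by Me3SiCl (Lipshutz-type) is reliable on β,β-disubstituted enones, and because the gem-dimethyl bridge shields one face of the enone the allyl group should enter anti to it, which sets C10 (chain α, C20 β).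

Step 2
Reactants: 4
Product: 6 2-(4,6,6-trimethyl-2-oxobicyclo[3.1.1]hept-4-yl)acetaldehyde (CH2CHO anti to the bridge), via ozonide 5 (not isolated)
Conditions: O3, CH2Cl2, −78 °C; then PPh3, −78 → 23 °C
Reagents that add atoms: ozone, [O-][O+]=O
Why: Ozonolysis with reductive work-up cleaves the only C=C bond to the aldehyde and touches no stereocentre.

Step 3
Reactants: 6
Product: 7 4,6,6-trimethyl-4-(prop-2-ynyl)bicyclo[3.1.1]heptan-2-one (propargyl anti to the bridge)
Conditions: dimethyl (1-diazo-2-oxopropyl)phosphonate (1.3 equiv), K2CO3 (2 equiv), MeOH, 0 → 23 °C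
Reagents that add atoms: dimethyl (1-diazo-2-oxopropyl)phosphonate, COP(=O)(OC)C(=[N+]=[N-])C(C)=O
Why: Seyferth–Gilbert homologation in the Ohira–Bestmann form turns the aldehyde into the terminal alkyne under mild base, the hindered bridged ketone is inert, and an intramolecular aldol could only give a four-membered ring.

Step 4
Reactants: 7
Product: 10 4,6,6-trimethyl-4-[3-(trimethylsilyl)prop-2-ynyl]bicyclo[3.1.1]heptan-2-one, via dilithium enolate acetylide 8 (not isolated), via O,C-bis(trimethylsilyl) compound 9 (not isolated)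
Conditions: LDA (2.2 equiv), THF, −78 °C; Me3SiCl (2.5 equiv), −78 → 0 °C; then 1 M HCl, THF, 0 °C
Reagents that add atoms: chlorotrimethylsilane, C[Si](C)(C)Cl
Why: Double deprotonation (C9–H and alkyne C–H) followed by silylation and selective acid hydrolysis of the enol ether is a standard C-silylation of a terminal alkyne beside an enolisable ketone.

Step 5
Reactants: 10; 11 methyl bromoacetate
Product: 13 methyl 2-{4,6,6-trimethyl-2-oxo-4-[3-(trimethylsilyl)prop-2-ynyl]bicyclo[3.1.1]hept-3-yl}acetate (both side chains anti to the bridge), via lithium enolate 12 (not isolated)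
Conditions: LDA (1.1 equiv), THF, −78 °C; then 11 (1.3 equiv), DMPU, −78 → −30 °C
Reagents that add atoms: none
Why: Enolate alkylation can occur only at C9 because C7 is a cyclobutane bridgehead, and the reactive α-bromo ester should approach anti to the gem-dimethyl bridge, giving the arm α at C9 (a temporary centre, corrected in step 8).

Step 6
Reactants: 13
Product: 14 methyl 2-{4,6,6-trimethyl-2-oxo-4-[(Z)-3-(trimethylsilyl)allyl]bicyclo[3.1.1]hept-3-yl}acetate (key-step precursor)
Conditions: H2 (1 atm), Lindlar catalyst, quinoline, EtOAc–hexane, 23 °C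
Reagents that add atoms: none
Why: Lindlar semihydrogenation of a 1-silylalkyne is a standard cis-selective route to (Z)-vinylsilanes and leaves ketone and ester untouched.

Step 7
Reactants: 14
Product: 16 methyl 8-oxo-13,14,15,16,17-pentanor-9-epi-labd-2-en-12-oate (trans-fused; 9α arm), via silyl enol ether 15 (not isolated)
Conditions: Me3SiOTf (0.3 equiv), 2,6-di-tert-butyl-4-methylpyridine (0.1 equiv), CH2Cl2, −78 → 0 °C; then 1 M HCl, THF, 0 °C
Reagents that add atoms: none
Why: Proposed new method: O-silylation of the C8 carbonyl by Me3SiOTf should let the strained C4–C7 bond, which lies parallel to the carbonyl π system, heterolyse to a tertiary C4 cation and the C7=C8 silyl enol ether; the cation is then attacked by the silicon-bearing C3 of the vinylsilane, and the β-silyl cation at C2 gives up Me3Si+ to triflate, which restores the promoter and leaves the Δ2 alkene, so that 15 is an isomer of 14. The closest known reaction types are the Me3SiI- or BF3-induced cyclobutane opening of nopinone-type pinane ketones to p-menthyl cations and the vinylsilane-terminated cation–olefin cyclisation, which have not been joined in one operation. Ring A closes in the 6-endo mode at the vinylsilane through a chair-like array in which the C4 cation on C5 and the chain on C10 are both equatorial on the half-chair of ring B. No stereocentre is created; the trans fusion is dictated by C5 of verbenone and by C10 from step 1, because the cation and the chain are trans on ring B and cannot reach each other in a cis-decalin array. The step needs ipso capture at C3 to beat proton loss from the cation: the Z geometry is the one that allows endocyclic closure with β-silicon stabilisation, the counter-ion is non-nucleophilic, the hindered pyridine removes acid that would protodesilylate, and the low temperature disfavours E1.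

Step 8
Reactants: 16
Product: 18 methyl 8-oxo-13,14,15,16,17-pentanorlabdan-12-oate (9β arm), via 9β-epimer 17 (not isolated)
Conditions: NaOMe (0.3 equiv), MeOH, 23 °C; then 10% Pd/C, H2 (1 atm), same flask, 23 °C
Reagents that add atoms: none
Why: Base equilibration through the C8–C9 enolate should move the arm from the axial α to the equatorial β position (three syn-axial contacts are relieved), which sets C9 under thermodynamic control, and catalytic hydrogenation then saturates the disubstituted Δ2 alkene without creating a stereocentre.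

Step 9
Reactants: 18
Product: 20 methyl 8-(trifluoromethylsulfonyloxy)-13,14,15,16,17-pentanorlabd-7-en-12-oate, via potassium enolate 19 (not isolated)
Conditions: KHMDS (1.2 equiv), THF, −78 °C; PhNTf2 (1.3 equiv), −78 → 0 °C; 1 M HCl wash
Reagents that add atoms: N-phenylbis(trifluoromethanesulfonimide), O=S(=O)(N(c1ccccc1)S(=O)(=O)C(F)(F)F)C(F)(F)F
Why: Kinetic enolisation with a bulky amide takes the unhindered C7 methylene (C9–H sits beside the quaternary C10 and the ester is less acidic than the ketone), and O-triflation fixes the enolate as the Δ7 enol triflate.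

Step 10
Reactants: 20
Product: 21 methyl 13,14,15,16-tetranorlabd-7-en-12-oate
Conditions: MeZnCl (2 equiv), Pd(PPh3)4 (5 mol%), THF, 50 °C
Reagents that add atoms: methylzinc chloride, C[Zn]Cl
Why: Negishi cross-coupling of an enol triflate with a methylzinc reagent tolerates the ester and places C17 on C8 with the alkene fixed at Δ7.

Step 11
Reactants: 21
Product: 22 13,14,15,16-tetranorlabd-7-en-12-al
Conditions: DIBAL-H (1.1 equiv), CH2Cl2, −78 °C; MeOH, then aq. Rochelle salt
Reagents that add atoms: none
Why: Partial ester reduction with DIBAL-H at −78 °C stops at the aluminium hemiacetal, which releases the aldehyde on work-up, and the trisubstituted alkene is inert.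

Step 12
Reactants: 22; 23 ethyltriphenylphosphonium iodide
Product: 24 (12Z)-13-iodo-14,15-dinorlabda-7,12-diene
Conditions: 23 (2.2 equiv), n-BuLi, THF, 0 °C; I2, −78 °C; NaHMDS, −20 °C; then 22, −78 → −20 °C
Reagents that add atoms: iodine, II
Why: Wittig olefination with the α-iodo ylide (Stork–Zhao-type iodoalkylidenation) is Z-selective and places iodine cis to C11, the geometry that the later coupling transfers to the diene.

Step 13
Reactants: 24
Product: 25 (12Z)-13-iodo-14,15-dinorlabd-12-ene-7α,8α-diol
Conditions: OsO4 (2 mol%), NMO (1.5 equiv), acetone–H2O, 23 °C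
Reagents that add atoms: N-methylmorpholine N-oxide, C[N+]1([O-])CCOCC1; water, O
Why: Upjohn dihydroxylation should take the electron-rich Δ7 alkene much faster than the halogen-deactivated iodoalkene and from the α face, opposite the axial C20 methyl, which sets C8 (8α-OH, 8β-CH3) and gives the 7α-alcohol.

Step 14
Reactants: 25; 26 tributyl(vinyl)stannane
Product: 27 (12Z)-labda-12,14-diene-7α,8α-diol
Conditions: 26 (1.5 equiv), Pd(PPh3)4 (5 mol%), CuI (10 mol%), DMF, 45 °C
Reagents that add atoms: none
Why: Stille coupling proceeds with retention at the vinyl iodide under neutral conditions that tolerate the free diol, so the 12Z diene should result.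

Step 15
Reactants: 27
Product: 28 (12Z)-8α-hydroxylabda-12,14-dien-7-one
Conditions: IBX (1.5 equiv), DMSO, 23 °C
Reagents that add atoms: none
Why: IBX oxidation converts the secondary axial 7α-alcohol of a secondary–tertiary 1,2-diol into the α-hydroxy ketone without C–C cleavage and leaves the tertiary alcohol and the diene alone.

Step 16
Reactants: 28
Product: 30 (12Z)-6α,8α-dihydroxylabda-12,14-dien-7-one, via dipotassium alkoxide enolate 29 (not isolated)
Conditions: KHMDS (2.4 equiv), THF, −78 → −40 °C; 2-(phenylsulfonyl)-3-phenyloxaziridine (1.4 equiv), −78 °C; AcOH quench at −78 °C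
Reagents that add atoms: 2-(phenylsulfonyl)-3-phenyloxaziridine, O=S(=O)(c1ccccc1)N1OC1c1ccccc1
Why: Davis enolate hydroxylation works because the ketone can enolise only toward C6 and the oxaziridine ignores the diene, and oxygen should arrive on the α face since the β face of C6 is blocked by the syn-axial C19 and C20 methyls, which sets C6 as the equatorial 6α-alcohol.

Step 17
Reactants: 30
Product: 31 (12Z)-6α-acetoxy-8α-hydroxylabda-12,14-dien-7-one
Conditions: Ac2O (1.5 equiv), pyridine, DMAP (5 mol%), CH2Cl2, 0 → 23 °C
Reagents that add atoms: acetic anhydride, CC(=O)OC(C)=O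
Why: DMAP-catalysed acetylation takes the secondary 6α-hydroxyl, while the tertiary 8α-hydroxyl is too hindered to compete under these conditions.

Step 18
Reactants: 31
Product: 32 (12Z)-6α-acetoxylabda-12,14-diene-7β,8α-diol (target CNP0138393.1)
Conditions: NaBH4, CeCl3·7H2O, MeOH, −78 °C; AcOH quench
Reagents that add atoms: none
Why: Luche-type borohydride reduction should deliver hydride to C7 axially from the α face, anti to the adjacent axial 8β-methyl, which sets C7 as the equatorial 7β-alcohol, and the cold cerium-buffered medium suppresses acetyl migration.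

Compound list
1 | (1R,5R)-(+)-verbenone | O=C1C=C(C)[C@H]2C[C@@H]1C2(C)C | starting material
2 | allylmagnesium bromide | C=CC[Mg]Br | starting material
3 | 4-allyl-4,6,6-trimethyl-2-(trimethylsilyloxy)bicyclo[3.1.1]hept-2-ene, allyl anti to the gem-dimethyl bridge | C[Si](C)(C)OC1=C[C@@](C)(CC=C)[C@H]2C[C@@H]1C2(C)C | intermediate
4 | 4-allyl-4,6,6-trimethylbicyclo[3.1.1]heptan-2-one, allyl anti to the gem-dimethyl bridge | O=C1C[C@@](C)(CC=C)[C@H]2C[C@@H]1C2(C)C | intermediate
5 | ozonide (1,2,4-trioxolane) of 4, mixture at the trioxolane carbon | O=C1C[C@@](C)(CC3OCOO3)[C@H]2C[C@@H]1C2(C)C | intermediate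
6 | 2-(4,6,6-trimethyl-2-oxobicyclo[3.1.1]hept-4-yl)acetaldehyde, CH2CHO anti to the bridge | O=C1C[C@@](C)(CC=O)[C@H]2C[C@@H]1C2(C)C | intermediate
7 | 4,6,6-trimethyl-4-(prop-2-ynyl)bicyclo[3.1.1]heptan-2-one, propargyl anti to the bridge | O=C1C[C@@](C)(CC#C)[C@H]2C[C@@H]1C2(C)C | intermediate
8 | dilithium enolate acetylide of 7 | [Li]OC1=C[C@@](C)(CC#C[Li])[C@H]2C[C@@H]1C2(C)C | intermediate
9 | 2-(trimethylsilyloxy)-4-[3-(trimethylsilyl)prop-2-ynyl]-4,6,6-trimethylbicyclo[3.1.1]hept-2-ene | C[Si](C)(C)OC1=C[C@@](C)(CC#C[Si](C)(C)C)[C@H]2C[C@@H]1C2(C)C | intermediate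
10 | 4,6,6-trimethyl-4-[3-(trimethylsilyl)prop-2-ynyl]bicyclo[3.1.1]heptan-2-one, chain anti to the bridge | O=C1C[C@@](C)(CC#C[Si](C)(C)C)[C@H]2C[C@@H]1C2(C)C | intermediate
11 | methyl bromoacetate | COC(=O)CBr | starting material
12 | lithium enolate of 10 | [Li]OC1=C[C@@](C)(CC#C[Si](C)(C)C)[C@H]2C[C@@H]1C2(C)C | intermediate
13 | methyl 2-{4,6,6-trimethyl-2-oxo-4-[3-(trimethylsilyl)prop-2-ynyl]bicyclo[3.1.1]hept-3-yl}acetate, both side chains anti to the bridge | O=C1[C@@H](CC(=O)OC)[C@@](C)(CC#C[Si](C)(C)C)[C@H]2C[C@@H]1C2(C)C | intermediate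
14 | methyl 2-{4,6,6-trimethyl-2-oxo-4-[(Z)-3-(trimethylsilyl)allyl]bicyclo[3.1.1]hept-3-yl}acetate, both side chains anti to the bridge | O=C1[C@@H](CC(=O)OC)[C@@](C)(C/C=C\[Si](C)(C)C)[C@H]2C[C@@H]1C2(C)C | intermediate
15 | methyl 8-(trimethylsilyloxy)-13,14,15,16,17-pentanor-9-epi-labda-2,7-dien-12-oate (5α-H, 10β-CH3, 9α arm) | COC(=O)C[C@@H]1C(O[Si](C)(C)C)=CC[C@H]2C(C)(C)C=CC[C@@]21C | intermediate
16 | methyl 8-oxo-13,14,15,16,17-pentanor-9-epi-labd-2-en-12-oate (trans-fused, 9α arm) | COC(=O)C[C@@H]1C(=O)CC[C@H]2C(C)(C)C=CC[C@@]21C | intermediate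
17 | methyl 8-oxo-13,14,15,16,17-pentanorlabd-2-en-12-oate (9β arm) | COC(=O)C[C@H]1C(=O)CC[C@H]2C(C)(C)C=CC[C@@]21C | intermediate
18 | methyl 8-oxo-13,14,15,16,17-pentanorlabdan-12-oate (9β arm) | COC(=O)C[C@H]1C(=O)CC[C@H]2C(C)(C)CCC[C@@]21C | intermediate
19 | potassium Δ7-enolate of 18 | COC(=O)C[C@H]1C(O[K])=CC[C@H]2C(C)(C)CCC[C@@]21C | intermediate
20 | methyl 8-(trifluoromethylsulfonyloxy)-13,14,15,16,17-pentanorlabd-7-en-12-oate | COC(=O)C[C@H]1C(OS(=O)(=O)C(F)(F)F)=CC[C@H]2C(C)(C)CCC[C@@]21C | intermediate
21 | methyl 13,14,15,16-tetranorlabd-7-en-12-oate | COC(=O)C[C@H]1C(C)=CC[C@H]2C(C)(C)CCC[C@@]21C | intermediate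
22 | 13,14,15,16-tetranorlabd-7-en-12-al | O=CC[C@H]1C(C)=CC[C@H]2C(C)(C)CCC[C@@]21C | intermediate
23 | ethyltriphenylphosphonium iodide | CC[P+](c1ccccc1)(c1ccccc1)c1ccccc1.[I-] | starting material
24 | (12Z)-13-iodo-14,15-dinorlabda-7,12-diene | I/C(C)=C\C[C@H]1C(C)=CC[C@H]2C(C)(C)CCC[C@@]21C | intermediate
25 | (12Z)-13-iodo-14,15-dinorlabd-12-ene-7α,8α-diol | I/C(C)=C\C[C@H]1[C@](C)(O)[C@H](O)C[C@H]2C(C)(C)CCC[C@@]21C | intermediate
26 | tributyl(vinyl)stannane | C=C[Sn](CCCC)(CCCC)CCCC | starting material
27 | (12Z)-labda-12,14-diene-7α,8α-diol | C=C/C(C)=C\C[C@H]1[C@](C)(O)[C@H](O)C[C@H]2C(C)(C)CCC[C@@]21C | intermediate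
28 | (12Z)-8α-hydroxylabda-12,14-dien-7-one | C=C/C(C)=C\C[C@H]1[C@](C)(O)C(=O)C[C@H]2C(C)(C)CCC[C@@]21C | intermediate
29 | dipotassium 8-alkoxide Δ6-enolate of 28 | C=C/C(C)=C\C[C@H]1[C@](C)(O[K])C(O[K])=C[C@H]2C(C)(C)CCC[C@@]21C | intermediate
30 | (12Z)-6α,8α-dihydroxylabda-12,14-dien-7-one | C=C/C(C)=C\C[C@H]1[C@](C)(O)C(=O)[C@H](O)[C@H]2C(C)(C)CCC[C@@]21C | intermediate
31 | (12Z)-6α-acetoxy-8α-hydroxylabda-12,14-dien-7-one | C=C/C(C)=C\C[C@H]1[C@](C)(O)C(=O)[C@H](OC(C)=O)[C@H]2C(C)(C)CCC[C@@]21C | intermediate
32 | (12Z)-6α-acetoxylabda-12,14-diene-7β,8α-diol (5S,6R,7S,8S,9R,10S) | C=C/C(C)=C\C[C@H]1[C@](C)(O)[C@@H](O)[C@H](OC(C)=O)[C@H]2C(C)(C)CCC[C@@]21C | target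

Total step count: 18. Longest linear sequence: 18 steps (1 to 32).

Steps most likely to fail

Step 7 (proposed new method): loss of a proton from the C4 cation, directly or after a hydride shift from C5, may outrun ring closure at the hindered silicon-bearing carbon, and adventitious acid may protodesilylate the chain. The fallback uses known chemistry, sets out from 14 and comes back at 15; it separates bond cleavage from ring closure. Me3SiI (Me3SiCl, NaI, MeCN, 0 °C), the established reagent for opening nopinone-type ketones, should convert 14 into methyl 2-{5-(2-iodopropan-2-yl)-6-methyl-2-(trimethylsilyloxy)-6-[(Z)-3-(trimethylsilyl)allyl]cyclohex-2-enyl}acetate F1. After evaporation, silver triflate with 2,6-di-tert-butylpyridine in CH2Cl2 at −78 °C should ionise the tertiary iodide irreversibly, and the ordinary vinylsilane-terminated cyclisation should give 15, which is hydrolysed to 16 as in step 7.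

Step 16: the second deprotonation beside the C8 alkoxide may be incomplete, and the new α-hydroxy ketone may undergo base-induced acyloin shift or over-oxidation before the quench. The fallback sets out from 28 and comes back at 30; it oxidises a neutral enol silane instead of an enolate (Rubottom oxidation). Me3SiOTf and Et3N in CH2Cl2 at 0 °C should give (12Z)-7,8α-bis(trimethylsilyloxy)labda-6,12,14-triene F2. One equivalent of dimethyldioxirane at −78 °C, which attacks the electron-rich enol ether far faster than the diene, should give after silyl migration (12Z)-6α,8α-bis(trimethylsilyloxy)labda-12,14-dien-7-one F3. Dilute HCl in THF then removes both silyl groups and gives 30.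

Step 12: the iodo ylide is thermally labile, so loss of iodine before the Wittig step and erosion of the Z/E ratio may lower the yield. The fallback sets out from 22 and comes back at 27; it builds the halogen-bearing alkene by cross-coupling instead of a Wittig reaction. Ramirez olefination (CBr4, PPh3, CH2Cl2, 0 °C) should give 13,13-dibromo-14,15,16-trinorlabda-7,12-diene F4. Palladium-catalysed trans-selective Negishi monomethylation (MeZnCl, PdCl2(DPEphos), THF) replaces the bromine trans to C11 and should give (12Z)-13-bromo-14,15-dinorlabda-7,12-diene F5. Dihydroxylation as in step 13 should give (12Z)-13-bromo-14,15-dinorlabd-12-ene-7α,8α-diol F6, and Stille coupling with 26 as in step 14 gives 27.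

Further compounds
F1 | step 7 | methyl 2-{5-(2-iodopropan-2-yl)-6-methyl-2-(trimethylsilyloxy)-6-[(Z)-3-(trimethylsilyl)allyl]cyclohex-2-enyl}acetate | COC(=O)C[C@@H]1C(O[Si](C)(C)C)=CC[C@@H](C(C)(C)I)[C@]1(C)C/C=C\[Si](C)(C)C
F2 | step 16 | (12Z)-7,8α-bis(trimethylsilyloxy)labda-6,12,14-triene | C=C/C(C)=C\C[C@H]1[C@](C)(O[Si](C)(C)C)C(O[Si](C)(C)C)=C[C@H]2C(C)(C)CCC[C@@]21C
F3 | step 16 | (12Z)-6α,8α-bis(trimethylsilyloxy)labda-12,14-dien-7-one | C=C/C(C)=C\C[C@H]1[C@](C)(O[Si](C)(C)C)C(=O)[C@H](O[Si](C)(C)C)[C@H]2C(C)(C)CCC[C@@]21C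
F4 | step 12 | 13,13-dibromo-14,15,16-trinorlabda-7,12-diene | BrC(Br)=CC[C@H]1C(C)=CC[C@H]2C(C)(C)CCC[C@@]21C
F5 | step 12 | (12Z)-13-bromo-14,15-dinorlabda-7,12-diene | Br/C(C)=C\C[C@H]1C(C)=CC[C@H]2C(C)(C)CCC[C@@]21C
F6 | step 12 | (12Z)-13-bromo-14,15-dinorlabd-12-ene-7α,8α-diol | Br/C(C)=C\C[C@H]1[C@](C)(O)[C@H](O)C[C@H]2C(C)(C)CCC[C@@]21C
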